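**Retrosynthetic overview**

- Feature: in the ten-membered carbocycle C1–C10 the γ-lactone oxygen on C6 and the hydroxyl on C3 are 1,4-related and on opposite faces across the Z C4=C5 alkene (O–C6–C5=C4(CH3)–C3–O), with the lactone trans-fused at C6–C7.
- Last ring: the C6–O (lactone) and C3–O bonds are cut back to a (3Z,5Z)-cyclodeca-3,5-dienyl acrylic acid, to be closed by palladium-catalysed 1,4-acetoxylactonisation; silyl and acetyl removal follow.
- First ring: the C4–C5 bond is cut to a (Z)-2-iodoalkene (C3=C4) and a (Z)-vinylstannane (C5=C6), joined by intramolecular Stille coupling; the acrylic acid is then grown from a C11–C12 silyloxyethyl arm.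
- C7–C8 is cut to an (R)-propargylic mesylate (C5–C7, C11, C12) and a C8 aldehyde from (S)-linalool (C10, C9, C1–C3), joined by an anti-selective allenylindium addition.
- Ring order: carbocycle (step 14), then α-methylene-γ-lactone (step 18).

Key step: step 18

Assumption: germacrane numbering is used throughout (C10 = C(CH3)OH, C1–C2 = CH2CH2, C3 = CHOH, C4=C5 alkene with CH3 on C4, C6 = OCH, C7 = fusion CH, C8 = ester CH, C9 = CH2, C11/C12/C13 = lactone α-carbon/carbonyl/methylene), and (S)-linalool is taken as purchasable in high enantiomeric purity.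

**Fragment A (C8 aldehyde)**

Step 1
Reactants: 1 (S)-linalool
Product: 2 (3S)-3,7-dimethyl-3-(triethylsilyloxy)octa-1,6-diene
Conditions: Et3SiOTf, 2,6-lutidine, CH2Cl2, −78 → 0 °C
Reagents that add atoms: triethylsilyl triflate, CC[Si](CC)(CC)OS(=O)(=O)C(F)(F)F
Why: Silyl ether formation with the triflate caps the hindered tertiary allylic C10–OH under non-acidic conditions, and the C10 stereocentre is carried over unchanged from the chiral pool.

Step 2
Reactants: 2 (3S)-3,7-dimethyl-3-(triethylsilyloxy)octa-1,6-diene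
Product: 4 (3S)-3,7-dimethyl-3-(triethylsilyloxy)oct-6-en-1-ol, via alkylborane 3 (not isolated)
Conditions: 9-BBN, THF, 0 °C → rt; then NaOH, H2O2, 0 °C
Reagents that add atoms: hydrogen peroxide, OO; 9-borabicyclo[3.3.1]nonane, B1C2CCCC1CCC2 (kept only in 3)
Why: Anti-Markovnikov hydroboration–oxidation, in which the bulky borane should add only to the monosubstituted vinyl group and leave the trisubstituted alkene alone, puts oxygen on C8.

Step 3
Reactants: 4 (3S)-3,7-dimethyl-3-(triethylsilyloxy)oct-6-en-1-ol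
Product: 5 (3S)-3,7-dimethyl-3-(triethylsilyloxy)oct-6-enal (fragment A)
Conditions: Dess–Martin periodinane, NaHCO3, CH2Cl2, 0 °C → rt
Reagents that add atoms: none
Why: Dess–Martin oxidation of the primary alcohol under buffered conditions should give the β-silyloxy aldehyde without elimination, and there is no stereocentre α to the carbonyl.

**Fragment B (propargylic mesylate)**

Step 4
Reactants: 6 methyl 3-hydroxypropanoate
Product: 7 methyl 3-(triethylsilyloxy)propanoate
Conditions: Et3SiCl, imidazole, CH2Cl2, 0 °C → rt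
Reagents that add atoms: chlorotriethylsilane, CC[Si](Cl)(CC)CC
Why: Silyl ether formation gives the future C12 oxygen a primary triethylsilyl group that can later be oxidised off directly under Swern conditions.

Step 5
Reactants: 7 methyl 3-(triethylsilyloxy)propanoate; 8 ethynyltrimethylsilane
Product: 10 5-(triethylsilyloxy)-1-(trimethylsilyl)pent-1-yn-3-one, via lithium trimethylsilylacetylide 9 (not isolated)
Conditions: 8, n-BuLi, THF, −78 °C; BF3·OEt2; then 7, −78 °C
Reagents that add atoms: n-butyllithium, [Li]CCCC (lithium kept only in 9)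
Why: BF3-promoted acylation of a lithium acetylide by an ester is a known ynone synthesis that should stop at the ketone at −78 °C.

Step 6
Reactants: 10 5-(triethylsilyloxy)-1-(trimethylsilyl)pent-1-yn-3-one
Product: 11 (3R)-5-(triethylsilyloxy)-1-(trimethylsilyl)pent-1-yn-3-ol
Conditions: RuCl[(R,R)-TsDPEN](p-cymene) (cat.), propan-2-ol, rt
Reagents that add atoms: none
Why: Noyori asymmetric transfer hydrogenation of an alkynyl ketone, where the (R,R)-catalyst should deliver hydride to the face that gives the (R)-propargylic alcohol, sets the centre that becomes C7.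

Step 7
Reactants: 11 (3R)-5-(triethylsilyloxy)-1-(trimethylsilyl)pent-1-yn-3-ol
Product: 12 (3R)-5-(triethylsilyloxy)-1-(trimethylsilyl)pent-1-yn-3-yl methanesulfonate (fragment B)
Conditions: MsCl, Et3N, CH2Cl2, −78 → 0 °C, used crude
Reagents that add atoms: methanesulfonyl chloride, CS(Cl)(=O)=O
Why: Sulfonylation at oxygen retains the (R) configuration and supplies the leaving group for the allenylmetal formation.

**Coupling and chain elaboration**

Step 8
Reactants: 5 (3S)-3,7-dimethyl-3-(triethylsilyloxy)oct-6-enal; 12 (3R)-mesylate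
Product: 14 anti homopropargylic alcohol (7S,8R,10S) Me3Si–C5≡C6–C7H(CH2CH2OSiEt3)–C8H(OH)–C9H2–C10(CH3)(OSiEt3)–C1H2–C2H2–C3H=C(CH3)2, via allenylindium 13 (not isolated)
Conditions: Pd(dppf)Cl2 (5 mol%), InI, THF–HMPA 3:1, rt
Reagents that add atoms: indium monoiodide, [In]I (kept only in 13)
Why: In this Marshall propargylation zerovalent palladium displaces the mesylate anti and hands a chiral allenyl group to indium, which adds to the aldehyde through a cyclic SE2′ transition state, so C7 is set by net inversion of the (R)-mesylate and C8 by the anti preference of the reagent, independent of the remote C10 centre (any minor syn isomer to be removed by chromatography).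

Step 9
Reactants: 14 anti homopropargylic alcohol; 15 isobutyryl chloride
Product: 16 C8 isobutyrate of 14 (7S,8R,10S)
Conditions: pyridine, DMAP (cat.), CH2Cl2, 0 °C → rt
Reagents that add atoms: none
Why: DMAP-catalysed acylation of the only free hydroxyl installs the C8 ester of the target, which then serves as its own protecting group.

Step 10
Reactants: 16 C8 isobutyrate
Product: 18 C3 aldehyde (7S,8R,10S) Me3Si–C5≡C6–C7H(CH2CH2OSiEt3)–C8H(OCOCH(CH3)2)–C9H2–C10(CH3)(OSiEt3)–C1H2–C2H2–C3H=O, via ozonide 17 (not isolated)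
Conditions: O3, CH2Cl2, −78 °C, Sudan Red 7B end point; then PPh3, → rt
Reagents that add atoms: ozone, [O-][O+]=O
Why: Ozonolysis with reductive work-up should cleave the electron-rich trisubstituted alkene well before the silylated alkyne reacts, freeing C3 as the aldehyde.

Step 11
Reactants: 18 C3 aldehyde
Product: 19 (3Z)-vinyl iodide (7S,8R,10S), chain end –C2H2–C3H=C4(CH3)I with iodine cis to C2
Conditions: [Ph3PEt]I, n-BuLi, THF; I2, −78 °C; NaN(SiMe3)2; then 18, −78 → −20 °C
Reagents that add atoms: ethyltriphenylphosphonium iodide, CC[P+](c1ccccc1)(c1ccccc1)c1ccccc1.[I-]; iodine, II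
Why: The Stork–Zhao-type iodo-Wittig olefination with the α-iodoethylidene ylide proceeds under kinetic control to the (Z)-2-iodoalkene, which fixes the C3=C4 geometry and places the C4 methyl, while the low temperature spares the ester.

Step 12
Reactants: 19 (3Z)-vinyl iodide
Product: 20 alkynylstannane (7S,8R,10S), Bu3Sn–C5≡C6 in place of Me3Si–C5≡C6
Conditions: (Bu3Sn)2O, Bu4NF (2 mol%), THF, 60 °C
Reagents that add atoms: bis(tributyltin) oxide, CCCC[Sn](CCCC)(CCCC)O[Sn](CCCC)(CCCC)CCCC
Why: Fluoride-catalysed silicon-to-tin exchange at the alkyne carbon stannylates the acetylide as it is released, which avoids the strong bases that the vinyl iodide and the ester would not tolerate.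

Step 13
Reactants: 20 alkynylstannane
Product: 22 (3Z,5Z)-iodo vinylstannane (7S,8R,10S) Bu3Sn–C5H=C6H–C7H(CH2CH2OSiEt3)–C8H(OCOCH(CH3)2)–C9H2–C10(CH3)(OSiEt3)–C1H2–C2H2–C3H=C4(CH3)I, via stannyl zirconyl alkene 21 (not isolated)
Conditions: Cp2Zr(H)Cl, THF, rt; then H2O
Reagents that add atoms: zirconocene chloride hydride Cp2Zr(H)Cl, [H][Zr](Cl)(C1C=CC=C1)C1C=CC=C1 (kept only in 21)
Why: Hydrozirconation adds H and Zr syn with zirconium on the tin-bearing carbon, and protonolysis with retention should leave tin cis to C7, that is the (Z)-vinylstannane.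

Step 14
Reactants: 22 (3Z,5Z)-iodo vinylstannane
Product: 23 (3Z,5Z,7S,8R,10S)-8-isobutyryloxy-10,12-bis(triethylsilyloxy)-13-norgermacra-3,5-diene
Conditions: Pd2(dba)3·CHCl3 (10 mol%), AsPh3 (40 mol%), DMF, 1 mM, slow addition, 45 °C
Reagents that add atoms: none
Why: Intramolecular Stille coupling under high dilution forms the C4–C5 bond with retention at both alkenes and closes the ten-membered ring as its cisoid (3Z,5Z)-diene.

Step 15
Reactants: 23 macrocyclic bis-silyl ether
Product: 25 (3Z,5Z,7S,8R,10S)-8-isobutyryloxy-10-triethylsilyloxy-13-norgermacra-3,5-dien-12-al, via alkoxysulfonium chloride 24 (not isolated)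
Conditions: (COCl)2, DMSO, CH2Cl2, −78 → −40 °C; then Et3N, → 0 °C
Reagents that add atoms: dimethyl sulfoxide, CS(C)=O (kept only in 24)
Why: Under Swern conditions the chlorosulfonium salt should cleave only the primary triethylsilyl ether and oxidise it directly to the C12 aldehyde, while the hindered tertiary silyl ether on C10 stays in place.

Step 16
Reactants: 25 C12 aldehyde
Product: 27 (3Z,5Z,7R,8R,10S)-8-isobutyryloxy-10-triethylsilyloxygermacra-3,5,11(13)-trien-12-al, via Mannich base 26 (not isolated)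
Conditions: CH2=NMe2 I, Et3N, CH2Cl2, rt
Reagents that add atoms: dimethylmethyleneiminium iodide (Eschenmoser's salt), C=[N+](C)C.[I-]
Why: Mannich α-methylenation of the aldehyde followed by loss of dimethylamine installs C13 as the exocyclic methylene without touching the enolisable isobutyrate.

Step 17
Reactants: 27 α-methylene aldehyde
Product: 28 (3Z,5Z,7R,8R,10S)-8-isobutyryloxy-10-triethylsilyloxygermacra-3,5,11(13)-trien-12-oic acid
Conditions: NaClO2, NaH2PO4, 2-methylbut-2-ene, t-BuOH–H2O, 0 °C → rt
Reagents that add atoms: sodium chlorite, [Na+].[O-]Cl=O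
Why: Pinnick oxidation converts the enal to the acrylic acid under mildly acidic conditions, with the alkene scavenger trapping hypochlorous acid before it can reach the diene.

**Key step and endgame**

Step 18
Reactants: 28 dienyl acrylic acid
Product: 30 (3S,4Z,6R,7R,8R,10S)-3-acetoxy-8-isobutyryloxy-10-triethylsilyloxygermacra-4,11(13)-dien-12,6-olide, via allylpalladium acetate 29 (not isolated)
Conditions: Pd(OAc)2 (10 mol%), 1,4-benzoquinone (2 equiv), LiOAc (2 equiv), AcOH–acetone 1:4, rt, chloride-free
Reagents that add atoms: acetic acid, CC(=O)O; palladium diacetate, CC(=O)O[Pd]OC(C)=O (kept only in 29)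
Why: Proposed new method: divalent palladium binds the cisoid C3=C4–C5=C6 diene, the C12 carboxylate adds to C6 anti to the metal in a 5-exo closure of the γ-lactone, and the resulting anti,anti-allylpalladium acetate 29 passes acetate from the metal to C3 before benzoquinone reoxidises zerovalent palladium; the closest known reaction is the palladium-catalysed 1,4-acetoxylactonisation of cyclohexa- and cycloheptadienylacetic acids, which gives cis-fused lactones, so both the ten-membered diene and the trans fusion are untested. C6 is controlled by allylic 1,3-strain across the Z C5=C6 bond, which holds H7 in the alkene plane and leaves the acid on C7 over the diene face that makes H6 and H7 trans. C3 is controlled by inner-sphere delivery of acetate on the palladium face, opposite to the lactone oxygen, which gives the trans-1,4 pattern (3S,6R). The ring keeps C2 and C6 as anti substituents of the allyl unit, so collapse of 29 should leave the Z C4=C5 alkene. The step needs lactonisation to outrun intermolecular acetate attack (five-membered closure), inner-sphere rather than external acetate delivery (no chloride) and no transannular attack by the C10 oxygen (silyl ether).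

Step 19
Reactants: 30 lactone acetate silyl ether
Product: 31 (3S,4Z,6R,7R,8R,10S)-3-acetoxy-10-hydroxy-8-isobutyryloxygermacra-4,11(13)-dien-12,6-olide
Conditions: HF·pyridine, pyridine, THF, 0 °C → rt
Reagents that add atoms: none
Why: Fluoride-driven silyl ether cleavage buffered with pyridine should free the tertiary C10–OH without ionising the allylic esters or touching the α-methylene lactone.

Step 20
Reactants: 31 C3 acetate
Product: 32 CNP0163972.1, (3S,4Z,6R,7R,8R,10S)-3,10-dihydroxy-8-isobutyryloxygermacra-4,11(13)-dien-12,6-olide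
Conditions: Candida antarctica lipase B (immobilised), n-BuOH, MTBE, 40 °C
Reagents that add atoms: none
Why: Lipase-catalysed transesterification to butanol should take the unbranched acetyl group and leave the α-branched isobutyrate, and its neutral conditions avoid conjugate addition to the α-methylene lactone.

**Compound list**

1 | (S)-linalool | C=C[C@@](C)(O)CCC=C(C)C | starting material
2 | (3S)-3,7-dimethyl-3-(triethylsilyloxy)octa-1,6-diene | C=C[C@@](C)(O[Si](CC)(CC)CC)CCC=C(C)C | intermediate
3 | B-[(3R)-3,7-dimethyl-3-(triethylsilyloxy)oct-6-enyl]-9-borabicyclo[3.3.1]nonane (not isolated) | CC(C)=CCC[C@](C)(O[Si](CC)(CC)CC)CCB1C2CCCC1CCC2 | intermediate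
4 | (3S)-3,7-dimethyl-3-(triethylsilyloxy)oct-6-en-1-ol | OCC[C@@](C)(O[Si](CC)(CC)CC)CCC=C(C)C | intermediate
5 | (3S)-3,7-dimethyl-3-(triethylsilyloxy)oct-6-enal | O=CC[C@@](C)(O[Si](CC)(CC)CC)CCC=C(C)C | intermediate
6 | methyl 3-hydroxypropanoate | COC(=O)CCO | starting material
7 | methyl 3-(triethylsilyloxy)propanoate | COC(=O)CCO[Si](CC)(CC)CC | intermediate
8 | ethynyltrimethylsilane | C#C[Si](C)(C)C | starting material
9 | lithium (trimethylsilyl)acetylide (not isolated) | [Li]C#C[Si](C)(C)C | intermediate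
10 | 5-(triethylsilyloxy)-1-(trimethylsilyl)pent-1-yn-3-one | C[Si](C)(C)C#CC(=O)CCO[Si](CC)(CC)CC | intermediate
11 | (3R)-5-(triethylsilyloxy)-1-(trimethylsilyl)pent-1-yn-3-ol | C[Si](C)(C)C#C[C@H](O)CCO[Si](CC)(CC)CC | intermediate
12 | (3R)-5-(triethylsilyloxy)-1-(trimethylsilyl)pent-1-yn-3-yl methanesulfonate | C[Si](C)(C)C#C[C@H](OS(C)(=O)=O)CCO[Si](CC)(CC)CC | intermediate
13 | allenylindium iodide mesylate, axis fixed by anti displacement of the mesylate (not isolated) | C[Si](C)(C)C([In](I)OS(C)(=O)=O)=C=CCCO[Si](CC)(CC)CC | intermediate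
14 | anti homopropargylic alcohol (7S,8R,10S) | CC[Si](CC)(CC)OCC[C@@H](C#C[Si](C)(C)C)[C@H](O)C[C@@](C)(O[Si](CC)(CC)CC)CCC=C(C)C | intermediate
15 | isobutyryl chloride | CC(C)C(Cl)=O | starting material
16 | C8 isobutyrate (7S,8R,10S) | CC[Si](CC)(CC)OCC[C@@H](C#C[Si](C)(C)C)[C@H](OC(=O)C(C)C)C[C@@](C)(O[Si](CC)(CC)CC)CCC=C(C)C | intermediate
17 | ozonide of 16, 1,2,4-trioxolane at C3 (not isolated) | CC[Si](CC)(CC)OCC[C@@H](C#C[Si](C)(C)C)[C@H](OC(=O)C(C)C)C[C@@](C)(O[Si](CC)(CC)CC)CCC1OOC(C)(C)O1 | intermediate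
18 | C3 aldehyde (7S,8R,10S) | CC[Si](CC)(CC)OCC[C@@H](C#C[Si](C)(C)C)[C@H](OC(=O)C(C)C)C[C@@](C)(O[Si](CC)(CC)CC)CCC=O | intermediate
19 | (3Z)-vinyl iodide (7S,8R,10S) | CC[Si](CC)(CC)OCC[C@@H](C#C[Si](C)(C)C)[C@H](OC(=O)C(C)C)C[C@@](C)(O[Si](CC)(CC)CC)CC/C=C(/C)I | intermediate
20 | alkynylstannane (3Z,7S,8R,10S) | CC[Si](CC)(CC)OCC[C@@H](C#C[Sn](CCCC)(CCCC)CCCC)[C@H](OC(=O)C(C)C)C[C@@](C)(O[Si](CC)(CC)CC)CC/C=C(/C)I | intermediate
21 | 1-stannyl-1-zirconyl alkene (not isolated) | CC[Si](CC)(CC)OCC[C@@H](/C=C(/[Zr](Cl)(C1C=CC=C1)C1C=CC=C1)[Sn](CCCC)(CCCC)CCCC)[C@H](OC(=O)C(C)C)C[C@@](C)(O[Si](CC)(CC)CC)CC/C=C(/C)I | intermediate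
22 | (3Z,5Z)-iodo vinylstannane (7S,8R,10S) | CC[Si](CC)(CC)OCC[C@@H](/C=C\[Sn](CCCC)(CCCC)CCCC)[C@H](OC(=O)C(C)C)C[C@@](C)(O[Si](CC)(CC)CC)CC/C=C(/C)I | intermediate
23 | (3Z,5Z,7S,8R,10S)-8-isobutyryloxy-10,12-bis(triethylsilyloxy)-13-norgermacra-3,5-diene | CC[Si](CC)(CC)OCC[C@@H]1[C@H](OC(=O)C(C)C)C[C@@](C)(O[Si](CC)(CC)CC)CC/C=C(C)\C=C/1 | intermediate
24 | C12 alkoxydimethylsulfonium chloride (not isolated) | C[S+](C)OCC[C@@H]1[C@H](OC(=O)C(C)C)C[C@@](C)(O[Si](CC)(CC)CC)CC/C=C(C)\C=C/1.[Cl-] | intermediate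
25 | (3Z,5Z,7S,8R,10S)-8-isobutyryloxy-10-triethylsilyloxy-13-norgermacra-3,5-dien-12-al | O=CC[C@@H]1[C@H](OC(=O)C(C)C)C[C@@](C)(O[Si](CC)(CC)CC)CC/C=C(C)\C=C/1 | intermediate
26 | C11 dimethylaminomethyl aldehyde, Mannich base, C11 unassigned (not isolated) | CN(C)CC(C=O)[C@@H]1[C@H](OC(=O)C(C)C)C[C@@](C)(O[Si](CC)(CC)CC)CC/C=C(C)\C=C/1 | intermediate
27 | (3Z,5Z,7R,8R,10S)-8-isobutyryloxy-10-triethylsilyloxygermacra-3,5,11(13)-trien-12-al | C=C(C=O)[C@@H]1[C@H](OC(=O)C(C)C)C[C@@](C)(O[Si](CC)(CC)CC)CC/C=C(C)\C=C/1 | intermediate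
28 | (3Z,5Z,7R,8R,10S)-8-isobutyryloxy-10-triethylsilyloxygermacra-3,5,11(13)-trien-12-oic acid | C=C(C(=O)O)[C@@H]1[C@H](OC(=O)C(C)C)C[C@@](C)(O[Si](CC)(CC)CC)CC/C=C(C)\C=C/1 | intermediate
29 | allylpalladium acetate over C3–C5 of the closed lactone, drawn as its C3-bound form (not isolated) | C=C1C(=O)O[C@@H]2/C=C(/C)[C@@H]([Pd]OC(C)=O)CC[C@](C)(O[Si](CC)(CC)CC)C[C@@H](OC(=O)C(C)C)[C@@H]12 | intermediate
30 | (3S,4Z,6R,7R,8R,10S)-3-acetoxy-8-isobutyryloxy-10-triethylsilyloxygermacra-4,11(13)-dien-12,6-olide | C=C1C(=O)O[C@@H]2/C=C(/C)[C@@H](OC(C)=O)CC[C@](C)(O[Si](CC)(CC)CC)C[C@@H](OC(=O)C(C)C)[C@@H]12 | intermediate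
31 | (3S,4Z,6R,7R,8R,10S)-3-acetoxy-10-hydroxy-8-isobutyryloxygermacra-4,11(13)-dien-12,6-olide | C=C1C(=O)O[C@@H]2/C=C(/C)[C@@H](OC(C)=O)CC[C@](C)(O)C[C@@H](OC(=O)C(C)C)[C@@H]12 | intermediate
32 | CNP0163972.1, (3S,4Z,6R,7R,8R,10S)-3,10-dihydroxy-8-isobutyryloxygermacra-4,11(13)-dien-12,6-olide | C=C1C(=O)O[C@@H]2/C=C(/C)[C@@H](O)CC[C@](C)(O)C[C@@H](OC(=O)C(C)C)[C@@H]12 | target

**Step count**

Total: 20 steps. Longest linear sequence: 17 steps (6 → 32 through steps 4–7 and 8–20); the linalool branch is 16 steps.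

**Steps most likely to fail**

1. Step 18 (Proposed new method). The allylpalladium intermediate may undergo syn–anti isomerisation before acetate transfer and give the E alkene; the carboxylate may add on the other diene face and give cis fusion; or intermolecular acetoxylation may outrun lactonisation. Fallback by known chemistry, setting out from 28: sensitised photo-oxygenation (O2, tetraphenylporphyrin, hν, CH2Cl2, −20 °C) adds singlet oxygen across the cisoid diene in a [4+2] sense to give the 3,6-endoperoxide acid F1. Thiourea reduction of the O–O bond gives the cis-3,6-dihydroxy acid F2. Carbodiimide lactonisation of the 6-hydroxyl with the C12 acid (EDC·HCl, DMAP) gives the 3-epi hydroxy lactone F3. Mitsunobu inversion at C3 with acetic acid (PPh3, DIAD) then returns to the route at 30. The facial course of the cycloaddition relative to C7 would have to be established.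

2. Step 14. Slow transmetalation between the hindered Z partners may let intermolecular coupling, protodestannylation or Z-to-E isomerisation compete with closure of the strained ten-membered ring. Fallback, setting out from 22: iododestannylation (I2, CH2Cl2, 0 °C) with retention gives the (3Z,5Z)-bis(vinyl iodide) F4. Intramolecular reductive coupling of the two vinyl iodides with stoichiometric zerovalent nickel (Ni(cod)2, PPh3, DMF, high dilution) closes the C4–C5 bond without a tin transmetalation and returns to the route at 23.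

3. Step 20. The enzyme may not accept the macrocyclic secondary allylic acetate, so acyl transfer stalls; a switch to basic methanolysis would risk alkoxide addition to the α-methylene lactone. Fallback, setting out from 31: the methylene lactone is masked by conjugate addition of dimethylamine (Me2NH, THF–EtOH, 0 °C) to give the amine adduct F5. The acetate is removed by methanolysis (K2CO3, MeOH, 0 °C), under which the hindered isobutyrate should react more slowly, to give the hydroxy amine F6. Quaternisation with MeI gives the ammonium iodide F7, and elimination with aqueous NaHCO3 restores the methylene group and returns to the route at 32.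

**Further compounds**

F1 | step 18 | cis-3,6-epidioxy acid (endoperoxide of 28) | C=C(C(=O)O)[C@@H]1[C@H](OC(=O)C(C)C)C[C@@](C)(O[Si](CC)(CC)CC)CC[C@H]2OO[C@@H]1C=C2C
F2 | step 18 | cis-3,6-dihydroxy-(4Z)-enoic acid | C=C(C(=O)O)[C@@H]1[C@H](OC(=O)C(C)C)C[C@@](C)(O[Si](CC)(CC)CC)CC[C@@H](O)/C(C)=C\[C@H]1O
F3 | step 18 | 3-epi hydroxy lactone, C10 triethylsilyl ether | C=C1C(=O)O[C@@H]2/C=C(/C)[C@H](O)CC[C@](C)(O[Si](CC)(CC)CC)C[C@@H](OC(=O)C(C)C)[C@@H]12
F4 | step 14 | (3Z,5Z)-bis(vinyl iodide) | CC[Si](CC)(CC)OCC[C@@H](/C=C\I)[C@H](OC(=O)C(C)C)C[C@@](C)(O[Si](CC)(CC)CC)CC/C=C(/C)I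
F5 | step 20 | 13-dimethylamino adduct of 31, C11 unassigned | CN(C)CC1C(=O)O[C@@H]2/C=C(/C)[C@@H](OC(C)=O)CC[C@](C)(O)C[C@@H](OC(=O)C(C)C)[C@@H]12
F6 | step 20 | 13-dimethylamino adduct of 32, C11 unassigned | CN(C)CC1C(=O)O[C@@H]2/C=C(/C)[C@@H](O)CC[C@](C)(O)C[C@@H](OC(=O)C(C)C)[C@@H]12
F7 | step 20 | 13-trimethylammonium iodide of F6 | C[N+](C)(C)CC1C(=O)O[C@@H]2/C=C(/C)[C@@H](O)CC[C@](C)(O)C[C@@H](OC(=O)C(C)C)[C@@H]12.[I-]
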